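Divide before you integrate: take the target found over the electrophile consumed, and compare that ratio between readings.

in all of them: electrophile 0.50 M; gas 17 mM (held)
- Wednesday's: solid base 1.4 equiv; run made earlier
- Saturday's: solid base 2.2 equiv; run made earlier
- flask: solid base 1.00 equiv; time 2.0 min

| run | time / min | target / % | electrophile / % |
|---|---|---|---|
| Wednesday's | 0.200 | 32 | 76 |
| Wednesday's | 0.333 | 43 | 55 |
| Wednesday's | 0.667 | 69 | 29 |
| Wednesday's | 1.33 | 81 | 6 |
| Wednesday's | 2.50 | 80 | 2 |
| Saturday's | 0.500 | 59 | 43 |
| Saturday's | 1.00 | 81 | 18 |
| Saturday's | 1.33 | 80 | 9 |
| Saturday's | 2.00 | 84 | 4 |
| Saturday's | 2.50 | 80 | 1 |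

(readings scatter by 2 percentage points)

- solid, in amounts per volume of the solution: solid base
- at the start none of the solid base is in solution
- at the start none of the gas is in solution

- how much target there is at 2.0 min, in percent of the electrophile charged
- the change that raises the amount of target at 2.0 min, in percent of the electrophile charged most ("none" if none brings more than 2 percentage points) (blue / amber / green / red / none)
- amount of target at 2.0 min, in percent of the electrophile charged, after red

- blue: doubling the solubility of the solid base, all else as stated
- amber: doubling the transfer coefficient of the gas, all else as stated
- green: doubling the dissolution coefficient of the solid base, all else as stated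
- red: doubling the saturation concentration of gas, all else as stated

I began with the two runs, which differed in solid base, 1.4 equiv against 2.2 equiv. The division gave nearly the same figure at one late reading of each run: 0.862 for Wednesday's run at 1.33 min and 0.875 for Saturday's at 2.00 min, a gap within the scatter of 2 percentage points. I called their mean the kept fraction, the target held per electrophile consumed late in a run (the integral selectivity), 0.868. But the ratio moved with the clock: Wednesday's run gave 0.972 at 0.667 min and 0.816 at 2.50 min, so I used it for a reading at 2.0 min and no other time.

The flask's 1.00 equiv lay below both runs, so using the fraction there was an extrapolation. Yet at 1.33 min Saturday's run had 9% of its electrophile left against Wednesday's 6%, so the extra base had shown no faster consumption. I therefore took Saturday's 4% as the electrophile left at 2.0 min, and my reckoning gave 83.4% of target.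

The forecast, lower than my figure, gave 78%, none as the best change and 68% after red, expecting that “More gas (red or amber) should hurt”.

The flask held 84.0% of target at 2.0 min; the best change was none, and red gave 85.4%.

    electrophile + nucleophile → acid set free + target (k = 1.86 M⁻¹ s⁻¹)
    nucleophile + acid set free ⇌ protonated nucleophile, settled at all times (K = 17000 M⁻¹)
    acid set free + free base ⇌ salt of the base (K = 1260 M⁻¹, k = 0.139 M⁻¹ s⁻¹)
    solid base ⇌ free base, rate k4*(cs4 - [free base]) while solid is left; crystals form when [free base] > cs4 (solubility = 0.0570 M, k = 0.0224 s⁻¹)
    gas ⇌ nucleophile, rate k5*(csat - [nucleophile]) (kL = 14.5 s⁻¹)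
    free base + target → over-reaction product (k = 0.0686 M⁻¹ s⁻¹)

Over-reaction product stood at 13.5% in the flask at that time, with 2.6% of the electrophile left, so the flask's own kept fraction came to 0.862. On the neighbour charged with 0.20 M of electrophile, which had 2.4% left, the kept fraction of 0.868 gave 84.7%, and that neighbour held 79.7%.

(The readings come from a simulation with constants of no real substance, noise included.)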